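**Strategy.** The route rests on cutting C3–C4 of the pyranone ring C. This turns the flavanone into an achiral isomer, a 2-(1-arylvinyloxy)benzaldehyde. The feature exploited is that the formyl carbon C4 (on C4a of ring A) and the enol ether C2=C3 (on O1 at C8a) are ortho neighbours. A chiral cationic rhodium catalyst can therefore add the C4–H bond across C2=C3 in the endo sense. This single, fully atom-economical hydroacylation closes ring C, creates the C4 ketone and sets the only stereocentre, C2 (S). The precursor already carries both five-carbon side chains and comes from an aryl benzoate by Petasis methylenation.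

Key step: step 8

Remark on numbering: flavanone numbering (O1, C2, C3, C4, C4a, C5–C8, C8a; ring B primed) is used for all intermediates.
Assumption: the sense of induction of the bisphosphine cannot be predicted safely for this substrate class. Both ligand antipodes are commercial, and the route is written for the one that gives 15.

Step 1
Reactants: 1 1-bromo-4-(methoxymethoxy)benzene; 2 3-methylbut-2-enylboronic acid pinacol ester (prenyl-Bpin)
Product: 3 1-(methoxymethoxy)-4-(2-methylbut-3-en-2-yl)benzene
Conditions: Pd(OAc)2 (cat.), bulky biaryl dialkylphosphine tuned for γ-selectivity (cat.), K3PO4, MeCN–H2O, 70 °C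
Reagents that add atoms: none
Why: Ligand-controlled γ-selective Suzuki–Miyaura allylation, in which SE2′ transmetalation places palladium on the tertiary carbon and fast reductive elimination should fix the 1,1-dimethylallyl connectivity before σ–π–σ isomerisation, the MOM ether being inert to aqueous base.

Step 2
Reactants: 3 1-(methoxymethoxy)-4-(2-methylbut-3-en-2-yl)benzene
Product: 6 2-(methoxymethoxy)-5-(2-methylbut-3-en-2-yl)benzoic acid, via aryllithium 4 (not isolated), via lithium carboxylate 5 (not isolated)
Conditions: n-BuLi, TMEDA, Et2O, 0 °C; CO2, −78 °C to rt; cold 1 M HCl to pH 4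
Reagents that add atoms: carbon dioxide O=C=O
Why: Directed ortho-metalation, in which the MOM oxygen guides n-BuLi to one of two equivalent ortho positions (the side chain has no benzylic or allylic hydrogen) and carboxylation followed by a mildly acidic work-up should give the acid with the MOM group intact.

Step 3
Reactants: 7 2,4,6-trihydroxybenzaldehyde; 8 prenyl bromide (1-bromo-3-methylbut-2-ene)
Product: 9 2,4,6-trihydroxy-3-(3-methylbut-2-enyl)benzaldehyde
Conditions: KOH, MeOH–H2O, 0 °C to rt (1 equiv of 8)
Reagents that add atoms: none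
Why: C-allylation of the ambident phloroglucinol-type phenoxide in a protic medium that shields oxygen by hydrogen bonding, and since C3 and C5 are equivalent only one mono-C-prenyl isomer can form.

Step 4
Reactants: 9 2,4,6-trihydroxy-3-(3-methylbut-2-enyl)benzaldehyde
Product: 10 2-hydroxy-4,6-bis(methoxymethoxy)-3-(3-methylbut-2-enyl)benzaldehyde
Conditions: MOMCl (2.1 equiv), i-Pr2NEt, CH2Cl2, 0 °C
Reagents that add atoms: chloromethyl methyl ether COCCl
Why: Williamson-type O-alkylation under weak base, in which the non-chelated 4-OH should react first and then the less hindered 6-OH, while the 2-OH, pressed against the formyl oxygen by the neighbouring prenyl group, stays locked in its hydrogen bond and remains free as the future O1.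

Step 5
Reactants: 6 2-(methoxymethoxy)-5-(2-methylbut-3-en-2-yl)benzoic acid; 10 2-hydroxy-4,6-bis(methoxymethoxy)-3-(3-methylbut-2-enyl)benzaldehyde
Product: 11 2-formyl-3,5-bis(methoxymethoxy)-6-(3-methylbut-2-enyl)phenyl 2-(methoxymethoxy)-5-(2-methylbut-3-en-2-yl)benzoate
Conditions: DCC, DMAP (cat.), CH2Cl2, 0 °C to rt
Reagents that add atoms: none
Why: Steglich esterification, in which the acylpyridinium ion is reactive enough for chelated ortho-acylphenols (as in the ester precursors of Baker–Venkataraman chemistry) and the neutral medium spares MOM groups, aldehyde and alkenes while forming the O1–C2 bond.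

Step 6
Reactants: 11 aryl benzoate aldehyde
Product: 12 2-(dimethoxymethyl)-3,5-bis(methoxymethoxy)-6-(3-methylbut-2-enyl)phenyl 2-(methoxymethoxy)-5-(2-methylbut-3-en-2-yl)benzoate
Conditions: HC(OMe)3, PPTS (cat.), CH2Cl2, rt; Et3N quench
Reagents that add atoms: trimethyl orthoformate COC(OC)OC
Why: Acid-catalysed acetalisation with orthoformate as water scavenger masks the formyl group, which would otherwise be methylenated before the ester, under acidity too weak to touch MOM ethers, the aryl ester or the prenyl group.

Step 7
Reactants: 12 aryl benzoate dimethyl acetal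
Product: 14 2-({1-[2-(methoxymethoxy)-5-(2-methylbut-3-en-2-yl)phenyl]ethenyl}oxy)-4,6-bis(methoxymethoxy)-3-(3-methylbut-2-enyl)benzaldehyde, via enol ether acetal 13 (not isolated)
Conditions: Cp2TiMe2, toluene, 70 °C, dark; then PPTS (cat.), acetone–H2O, 0 °C
Reagents that add atoms: dimethyltitanocene C[Ti+2]C.[cH-]1cccc1.[cH-]1cccc1; water O
Why: Petasis methylenation turns the aryl ester C=O into the 1-aryloxy-1-arylethene (the non-Lewis-acidic titanium methylidene leaves acetal, MOM and alkenes alone), and the acetal of the trioxygenated benzaldehyde should then hydrolyse far faster than the aryl enol ether is C-protonated.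

Step 8
Reactants: 14 enol ether aldehyde
Product: 15 (2S)-5,7-bis(methoxymethoxy)-2-[2-(methoxymethoxy)-5-(2-methylbut-3-en-2-yl)phenyl]-8-(3-methylbut-2-enyl)chroman-4-one
Conditions: [Rh(cod)Cl]2 (2.5 mol %), DTBM-SEGPHOS (5 mol %, whichever enantiomer leads to 2S), NaBArF4 (5 mol %), 1,4-dioxane, 80 °C
Reagents that add atoms: none
Why: Proposed new method: cationic Rh(I) should insert into the formyl C4–H bond of 14, bind the C2=C3 enol ether held next to it by O1, pass hydride to C2 with rhodium going to the unhindered C3 (seven-membered acyl-rhodacycle) and then form C3–C4 by reductive elimination. The closest known reaction type is the enantioselective rhodium-catalysed endo-hydroacylation of ortho-allylbenzaldehydes and N-vinylindole-2-carbaldehydes bearing 1,1-disubstituted alkenes; here the CH2 (or N) of those tethers is replaced by the ether oxygen O1, a substrate class not yet shown. Ring C closes in a formal 6-endo-trig mode. The new stereocentre C2 is set in the hydride-insertion step, where the C2-symmetric bisphosphine pocket selects the enol ether face that leads to 2S. Regioselectivity (endo against the exo path to a 2-aryl-2-methylbenzofuran-3-one) is secured by the 1,1-disubstitution at C2, which makes the tertiary Rh–C2 alkyl and its quaternary-centre-forming elimination unfavourable under the bulky ligand. Chemoselectivity is secured because the C8 prenyl group is trisubstituted and out of reach of C4, the ring B vinyl group is neopentyl-like, has no allylic hydrogen and could react only intermolecularly, and decarbonylation is held back by chelation of the alkene and the C5 OMOM oxygen.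

Step 9
Reactants: 15 (2S)-tris-MOM flavanone
Product: 16 (2S)-5,7-dihydroxy-2-[2-hydroxy-5-(2-methylbut-3-en-2-yl)phenyl]-8-(3-methylbut-2-enyl)chroman-4-one (target)
Conditions: HCl (cat.), MeOH, 40 °C, short reaction time
Reagents that add atoms: none
Why: Acid-catalysed transacetalisation (methanolysis) of the three aryl MOM ethers, as used routinely on prenylated flavanones, is too mild to protonate the prenyl or vinyl groups and avoids the base-induced retro-oxa-Michael opening of ring C that would scramble C2.

**Compound list**
1 | 1-bromo-4-(methoxymethoxy)benzene | COCOc1ccc(Br)cc1 | starting material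
2 | 3-methylbut-2-enylboronic acid pinacol ester | CC(C)=CCB1OC(C)(C)C(C)(C)O1 | starting material
3 | 1-(methoxymethoxy)-4-(2-methylbut-3-en-2-yl)benzene | C=CC(C)(C)c1ccc(OCOC)cc1 | intermediate
4 | [2-(methoxymethoxy)-5-(2-methylbut-3-en-2-yl)phenyl]lithium | [Li]c1cc(C(C)(C)C=C)ccc1OCOC | intermediate
5 | lithium 2-(methoxymethoxy)-5-(2-methylbut-3-en-2-yl)benzoate | [Li+].[O-]C(=O)c1cc(C(C)(C)C=C)ccc1OCOC | intermediate
6 | 2-(methoxymethoxy)-5-(2-methylbut-3-en-2-yl)benzoic acid | C=CC(C)(C)c1ccc(OCOC)c(C(=O)O)c1 | intermediate
7 | 2,4,6-trihydroxybenzaldehyde | O=Cc1c(O)cc(O)cc1O | starting material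
8 | prenyl bromide | CC(C)=CCBr | starting material
9 | 2,4,6-trihydroxy-3-(3-methylbut-2-enyl)benzaldehyde | CC(C)=CCc1c(O)cc(O)c(C=O)c1O | intermediate
10 | 2-hydroxy-4,6-bis(methoxymethoxy)-3-(3-methylbut-2-enyl)benzaldehyde | CC(C)=CCc1c(OCOC)cc(OCOC)c(C=O)c1O | intermediate
11 | 2-formyl-3,5-bis(methoxymethoxy)-6-(3-methylbut-2-enyl)phenyl 2-(methoxymethoxy)-5-(2-methylbut-3-en-2-yl)benzoate | C=CC(C)(C)c1ccc(OCOC)c(C(=O)Oc2c(C=O)c(OCOC)cc(OCOC)c2CC=C(C)C)c1 | intermediate
12 | dimethyl acetal of 11 | C=CC(C)(C)c1ccc(OCOC)c(C(=O)Oc2c(C(OC)OC)c(OCOC)cc(OCOC)c2CC=C(C)C)c1 | intermediate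
13 | 1-aryloxy-1-arylethene dimethyl acetal (methylenated 12) | C=CC(C)(C)c1ccc(OCOC)c(C(=C)Oc2c(C(OC)OC)c(OCOC)cc(OCOC)c2CC=C(C)C)c1 | intermediate
14 | 2-({1-[2-(methoxymethoxy)-5-(2-methylbut-3-en-2-yl)phenyl]ethenyl}oxy)-4,6-bis(methoxymethoxy)-3-(3-methylbut-2-enyl)benzaldehyde | C=CC(C)(C)c1ccc(OCOC)c(C(=C)Oc2c(C=O)c(OCOC)cc(OCOC)c2CC=C(C)C)c1 | intermediate
15 | (2S)-5,7-bis(methoxymethoxy)-2-[2-(methoxymethoxy)-5-(2-methylbut-3-en-2-yl)phenyl]-8-(3-methylbut-2-enyl)chroman-4-one | C=CC(C)(C)c1ccc(OCOC)c([C@@H]2CC(=O)c3c(OCOC)cc(OCOC)c(CC=C(C)C)c3O2)c1 | intermediate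
16 | (2S)-5,7-dihydroxy-2-[2-hydroxy-5-(2-methylbut-3-en-2-yl)phenyl]-8-(3-methylbut-2-enyl)chroman-4-one | C=CC(C)(C)c1ccc(O)c([C@@H]2CC(=O)c3c(O)cc(O)c(CC=C(C)C)c3O2)c1 | target

**Totals.** Total step count: 9. Longest linear sequence: 7 (steps 3–9).

**Steps most likely to fail**

Step 8. Several processes could defeat the closure:
- exo insertion of the enol ether, giving rhodium at C2 and a five-membered ring;
- decarbonylation of the crowded, electron-rich acyl rhodium hydride;
- β-aryloxy elimination from the Rh–C3 alkyl;
- weak facial selectivity.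

The fallback sets out from 14 and comes back at 15, and it still closes ring C at C3–C4. A thiol-catalysed radical hydroacylation is used (tert-dodecanethiol cat., 1,1′-azobis(cyclohexanecarbonitrile), chlorobenzene, 100 °C). It generates the aroyl radical at C4, which should close 6-endo onto C3. The resulting C2 radical is benzylic and stabilised by O1, and hydrogen transfer from the thiol should give the racemic tris-MOM flavanone F1. A kinetic resolution by asymmetric transfer hydrogenation follows (Cp*RhCl[(R,R)-TsDPEN], HCO2H/Et3N, EtOAc, rt, stopped near half conversion), a method known for flavanones. It is expected to reduce the 2R enantiomer to the cis-(2R,4R)-flavan-4-ol F2. The unreacted 2S ketone 15 is separated by chromatography.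

Step 7. Methylenation of an ester flanked by three ortho substituents may be sluggish. The enol ether may also be hydrolysed along with the acetal. The fallback builds C2=C3 by elimination instead of carbonyl methylenation and needs no aldehyde protection. It sets out from aryllithium 4 (made from 3) and phenol 10, comes back at 14, and bypasses steps 5–7.
- Quenching 4 with 2-chloro-N-methoxy-N-methylacetamide at −78 °C should give the α-chloro ketone F3.
- NaBH4 in MeOH at 0 °C should give the racemic chlorohydrin F4.
- Mitsunobu etherification of F4 with 10 (DIAD, PPh3, THF) should give the racemic β-chloro ether F5.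
- E2 elimination of F5 with KOtBu in THF at 0 °C should deliver 14. The aldehyde is non-enolisable.

Step 4. Site selectivity between the two chelated hydroxyls may be poor. Protection at the wrong one would carry the prenyl group to C6 of the flavanone. The fallback removes the regiochemical question by reversing the order of events. It sets out from 7, comes back at 10, and also bypasses step 3.
- Treating 7 with MOMCl (2.1 equiv) and i-Pr2NEt should give 2-hydroxy-4,6-bis(methoxymethoxy)benzaldehyde F6. The two ortho hydroxyls of 7 are equivalent.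
- Iodination ortho to the free phenol (benzyltrimethylammonium dichloroiodate or NIS, CH2Cl2, 0 °C) should give 2-hydroxy-3-iodo-4,6-bis(methoxymethoxy)benzaldehyde F7.
- An α-selective Suzuki–Miyaura prenylation of F7 with 2 (Pd–NHC precatalyst of the PEPPSI-IPent type, KOH, THF, reflux) should give 10.

**Further compounds**
F1 | step 8 | racemic 5,7-bis(methoxymethoxy)-2-[2-(methoxymethoxy)-5-(2-methylbut-3-en-2-yl)phenyl]-8-(3-methylbut-2-enyl)chroman-4-one | C=CC(C)(C)c1ccc(OCOC)c(C2CC(=O)c3c(OCOC)cc(OCOC)c(CC=C(C)C)c3O2)c1
F2 | step 8 | (2R,4R)-5,7-bis(methoxymethoxy)-2-[2-(methoxymethoxy)-5-(2-methylbut-3-en-2-yl)phenyl]-8-(3-methylbut-2-enyl)chroman-4-ol | C=CC(C)(C)c1ccc(OCOC)c([C@H]2C[C@@H](O)c3c(OCOC)cc(OCOC)c(CC=C(C)C)c3O2)c1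
F3 | step 7 | 2-chloro-1-[2-(methoxymethoxy)-5-(2-methylbut-3-en-2-yl)phenyl]ethanone | C=CC(C)(C)c1ccc(OCOC)c(C(=O)CCl)c1
F4 | step 7 | racemic 2-chloro-1-[2-(methoxymethoxy)-5-(2-methylbut-3-en-2-yl)phenyl]ethanol | C=CC(C)(C)c1ccc(OCOC)c(C(O)CCl)c1
F5 | step 7 | racemic 2-{2-chloro-1-[2-(methoxymethoxy)-5-(2-methylbut-3-en-2-yl)phenyl]ethoxy}-4,6-bis(methoxymethoxy)-3-(3-methylbut-2-enyl)benzaldehyde | C=CC(C)(C)c1ccc(OCOC)c(C(CCl)Oc2c(C=O)c(OCOC)cc(OCOC)c2CC=C(C)C)c1
F6 | step 4 | 2-hydroxy-4,6-bis(methoxymethoxy)benzaldehyde | COCOc1cc(O)c(C=O)c(OCOC)c1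
F7 | step 4 | 2-hydroxy-3-iodo-4,6-bis(methoxymethoxy)benzaldehyde | COCOc1cc(OCOC)c(C=O)c(O)c1I
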